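The route rests on disconnecting the C1–C7 bond between the 3,4,5-trimethoxyphenyl ring and the benzylic carbinol carbon. The feature exploited is that the C7 alcohol lies next to the C8 stereocentre, whose aryl ether oxygen, helped by the neighbouring ortho-methoxy oxygen of the guaiacyl ring, can hold magnesium together with an aldehyde oxygen. Adding 3,4,5-trimethoxyphenylmagnesium bromide to this chelated α-aryloxy aldehyde forges C1–C7 and sets C7 (R) from C8 (R) in one operation, giving the threo skeleton. The precursor is a TBS-protected (R)-2-(guaiacyloxy)propanal, reached from ethyl (S)-lactate by Mitsunobu inversion with silylated dihydroconiferyl alcohol and DIBAL-H half-reduction; desilylation finishes the synthesis.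

Key step: step 5

Remark: the target is read as the threo (7R,8R) isomer. Neolignan numbering is used: C1–C6 is the trimethoxyphenyl ring, C7 the carbinol carbon, C8 the ether-bearing methine, C9 its methyl; on the guaiacyl ring C4' carries the ether oxygen, C3' the methoxy group and C1' the side chain.

Step 1
Reactants: 1 dihydroconiferyl alcohol [4-(3-hydroxypropyl)-2-methoxyphenol]
Product: 2 4-[3-(tert-butyldimethylsilyloxy)propyl]-2-methoxyphenol
Conditions: TBSCl (1.05 equiv), imidazole (2.2 equiv), CH2Cl2, 0 °C
Reagents that add atoms: tert-butyldimethylsilyl chloride, CC(C)(C)[Si](C)(C)Cl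
Why: Imidazole-promoted silyl ether formation, in which one equivalent of the bulky chlorosilane at 0 °C should take the unhindered primary alcohol in preference to the ortho-methoxy-flanked, internally hydrogen-bonded phenol.

Step 2
Reactants: 2 4-[3-(tert-butyldimethylsilyloxy)propyl]-2-methoxyphenol; 3 ethyl (S)-lactate [ethyl (2S)-2-hydroxypropanoate]
Product: 5 ethyl (2R)-2-{4-[3-(tert-butyldimethylsilyloxy)propyl]-2-methoxyphenoxy}propanoate, via oxyphosphonium salt 4 (not isolated)
Conditions: PPh3, DIAD (1.3 equiv each), THF, 0 °C → rt
Reagents that add atoms: none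
Why: Mitsunobu reaction, in which the phenol (pKa about 10) is an ideal pronucleophile and its phenoxide displaces triphenylphosphine oxide from the activated lactate 4 by SN2 next to the ester carbonyl, so C8 is installed with inversion, S to R.

Step 3
Reactants: 6 5-bromo-1,2,3-trimethoxybenzene
Product: 7 3,4,5-trimethoxyphenylmagnesium bromide (titrated solution in THF)
Conditions: Mg turnings (1.3 equiv), cat. BrCH2CH2Br, THF, 45 °C → rt
Reagents that add atoms: magnesium, [Mg]
Why: Grignard reagent formation by oxidative insertion of activated magnesium into the aryl C–Br bond, which the three inert methoxy groups tolerate and which gives no co-product.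

Step 4
Reactants: 5 ethyl (2R)-2-{4-[3-(tert-butyldimethylsilyloxy)propyl]-2-methoxyphenoxy}propanoate
Product: 9 (2R)-2-{4-[3-(tert-butyldimethylsilyloxy)propyl]-2-methoxyphenoxy}propanal, via aluminium hemiacetal 8 (not isolated)
Conditions: DIBAL-H (1.1 equiv), CH2Cl2, −78 °C; MeOH, then aq. Rochelle salt, 0 °C; dried, concentrated cold and used crude at once
Reagents that add atoms: none
Why: DIBAL-H half-reduction of an ester, in which a single hydride is delivered at −78 °C and the tetrahedral hemiacetal 8, held by coordination of aluminium to the α-aryloxy oxygen, should survive until the cold protic quench, while the cold, non-basic conditions leave C8 and the silyl ether untouched.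

Step 5
Reactants: 9 (2R)-2-{4-[3-(tert-butyldimethylsilyloxy)propyl]-2-methoxyphenoxy}propanal; 7 3,4,5-trimethoxyphenylmagnesium bromide
Product: 12 (1R,2R)-2-{4-[3-(tert-butyldimethylsilyloxy)propyl]-2-methoxyphenoxy}-1-(3,4,5-trimethoxyphenyl)propan-1-ol (surinamensinol A primary TBS ether), via magnesium chelate 10 (not isolated), via bromomagnesium alkoxide 11 (not isolated)
Conditions: MgBr2·OEt2 (2 equiv), CH2Cl2, −78 °C, 20 min; then 7 (2 equiv, THF solution), −78 → −40 °C; aq. NH4Cl
Reagents that add atoms: none
Why: The aldehyde is first locked by MgBr2 as chelate 10, a five-membered ring spanning the carbonyl oxygen and the C8 ether oxygen, with the C3' methoxy oxygen closing a second five-membered ring on the same magnesium, so that the weakly donating aryl ether becomes part of a tridentate grip and the O=C7–C8–O unit is held syn-periplanar. Aryl transfer from 7 to C7 on this chelate gives alkoxide 11, the closest known reaction type being the Cram-chelate addition of Grignard reagents to α-alkoxy aldehydes such as O-protected lactaldehydes. No ring is closed and one skeletal bond, C1–C7, is formed. The new C7 stereocentre is controlled by C8 through 1,2-induction: the aryl group enters from the chelate face that carries the C8 hydrogen, anti to the C9 methyl, which should give the syn (threo) 7R,8R isomer. The step needs facial selectivity at the carbonyl against the open-chain polar Felkin–Anh pathway that would lead to the erythro isomer; this is secured by pre-complexation with excess MgBr2·OEt2 in weakly coordinating CH2Cl2 at −78 °C, by limiting THF to the small volume that carries 7, and by a remote silyl ether too hindered to compete for magnesium. The low basicity of the aryl Grignard reagent at −78 °C should keep enolisation of the α-aryloxy aldehyde, and with it loss of C8 integrity, from competing.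

Step 6
Reactants: 12 (1R,2R)-2-{4-[3-(tert-butyldimethylsilyloxy)propyl]-2-methoxyphenoxy}-1-(3,4,5-trimethoxyphenyl)propan-1-ol
Product: 13 surinamensinol A
Conditions: TBAF (1.2 equiv), THF, 0 °C → rt
Reagents that add atoms: none
Why: Fluoride-induced desilylation driven by Si–F bond formation should free the primary alcohol under near-neutral conditions that avoid ionising the electron-rich benzylic C7 carbinol, so both stereocentres are kept.

Compound list
1 | dihydroconiferyl alcohol, 4-(3-hydroxypropyl)-2-methoxyphenol | COc1cc(CCCO)ccc1O | starting material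
2 | 4-[3-(tert-butyldimethylsilyloxy)propyl]-2-methoxyphenol | COc1cc(CCCO[Si](C)(C)C(C)(C)C)ccc1O | intermediate
3 | ethyl (S)-lactate, ethyl (2S)-2-hydroxypropanoate | C[C@H](O)C(=O)OCC | starting material
4 | ethyl (2S)-2-[(triphenylphosphonio)oxy]propanoate as its ion pair with the phenoxide of 2 (not isolated) | CCOC(=O)[C@H](C)O[P+](c1ccccc1)(c1ccccc1)c1ccccc1.COc1cc(CCCO[Si](C)(C)C(C)(C)C)ccc1[O-] | intermediate
5 | ethyl (2R)-2-{4-[3-(tert-butyldimethylsilyloxy)propyl]-2-methoxyphenoxy}propanoate | COc1cc(CCCO[Si](C)(C)C(C)(C)C)ccc1O[C@H](C)C(=O)OCC | intermediate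
6 | 5-bromo-1,2,3-trimethoxybenzene | COc1cc(Br)cc(OC)c1OC | starting material
7 | 3,4,5-trimethoxyphenylmagnesium bromide | COc1cc([Mg]Br)cc(OC)c1OC | intermediate
8 | diisobutylaluminium hemiacetal of 5, (2R)-2-aryloxy-1-ethoxypropyl O–Al(i-Bu)2 (not isolated) | COc1cc(CCCO[Si](C)(C)C(C)(C)C)ccc1O[C@H](C)C(OCC)O[Al](CC(C)C)CC(C)C | intermediate
9 | (2R)-2-{4-[3-(tert-butyldimethylsilyloxy)propyl]-2-methoxyphenoxy}propanal | COc1cc(CCCO[Si](C)(C)C(C)(C)C)ccc1O[C@H](C)C=O | intermediate
10 | magnesium bromide chelate of 9, Mg bound to the carbonyl, C8 ether and C3' methoxy oxygens (not isolated) | COc1cc(CCCO[Si](C)(C)C(C)(C)C)ccc1O[C@H](C)C=O.Br[Mg]Br | intermediate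
11 | bromomagnesium (1R,2R)-alkoxide of 12 (not isolated) | COc1cc(CCCO[Si](C)(C)C(C)(C)C)ccc1O[C@H](C)[C@H](O[Mg]Br)c1cc(OC)c(OC)c(OC)c1 | intermediate
12 | (1R,2R)-2-{4-[3-(tert-butyldimethylsilyloxy)propyl]-2-methoxyphenoxy}-1-(3,4,5-trimethoxyphenyl)propan-1-ol | COc1cc(CCCO[Si](C)(C)C(C)(C)C)ccc1O[C@H](C)[C@H](O)c1cc(OC)c(OC)c(OC)c1 | intermediate
13 | surinamensinol A, (1R,2R)-2-[4-(3-hydroxypropyl)-2-methoxyphenoxy]-1-(3,4,5-trimethoxyphenyl)propan-1-ol (7R,8R, threo) | COc1cc(CCCO)ccc1O[C@H](C)[C@H](O)c1cc(OC)c(OC)c(OC)c1 | target

Total step count: 6. Longest linear sequence: 5 (steps 1, 2, 4, 5, 6), with step 3 as the convergent branch.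

Steps most likely to fail

Step 5. What may go wrong is incomplete chelation of magnesium by the weakly basic aryl ether oxygen, made worse by THF competing for the metal, so that addition through the open-chain polar Felkin–Anh mode erodes the facial selectivity at C7. The fallback sets C7 by reduction instead of addition. It sets out from 12 of whatever C7 diastereomeric purity: Dess–Martin periodinane with NaHCO3 in CH2Cl2 should converge the material on the ketone (R)-2-{4-[3-(tert-butyldimethylsilyloxy)propyl]-2-methoxyphenoxy}-1-(3,4,5-trimethoxyphenyl)propan-1-one F1. L-Selectride in THF at −78 °C, a bulky non-chelating hydride that attacks anti to the aryloxy group (polar Felkin–Anh, which for the ketone leads to the threo alcohol), should then bring the material back to 12. Chelating hydrides are avoided because they would favour the erythro alcohol.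

Step 4. What may go wrong is delivery of a second hydride after premature collapse of the aluminium hemiacetal, or erosion of the C8 configuration while the sensitive aldehyde is handled. The fallback separates reduction from oxidation-level adjustment. It sets out from 5: LiBH4 in THF at 0 °C → rt should give the bench-stable alcohol (2R)-2-{4-[3-(tert-butyldimethylsilyloxy)propyl]-2-methoxyphenoxy}propan-1-ol F2, which can be purified and checked for enantiopurity. Dess–Martin periodinane with NaHCO3 in CH2Cl2 at 0 °C, a non-basic oxidation, should then deliver 9 for immediate use.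

Step 2. What may go wrong is slow coupling of the ortho-substituted, internally hydrogen-bonded phenol, so that the reduced azodicarboxylate is alkylated instead, or incomplete inversion at C8. The fallback activates the lactate separately as a sulfonate. It sets out from 3: Tf2O and 2,6-lutidine in CH2Cl2 at −78 °C should give ethyl (2S)-2-[(trifluoromethylsulfonyl)oxy]propanoate F3. The potassium phenoxide of 2 (K2CO3, MeCN, 0 °C → rt) should displace the triflate by SN2 with inversion, coming back to the route at 5.

Further compounds
F1 | step 5 | (R)-2-{4-[3-(tert-butyldimethylsilyloxy)propyl]-2-methoxyphenoxy}-1-(3,4,5-trimethoxyphenyl)propan-1-one | COc1cc(CCCO[Si](C)(C)C(C)(C)C)ccc1O[C@H](C)C(=O)c1cc(OC)c(OC)c(OC)c1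
F2 | step 4 | (2R)-2-{4-[3-(tert-butyldimethylsilyloxy)propyl]-2-methoxyphenoxy}propan-1-ol | COc1cc(CCCO[Si](C)(C)C(C)(C)C)ccc1O[C@H](C)CO
F3 | step 2 | ethyl (2S)-2-[(trifluoromethylsulfonyl)oxy]propanoate | CCOC(=O)[C@H](C)OS(=O)(=O)C(F)(F)F
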